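**Plan**

- Numbering: the bicycle is treated as an octahydronaphthalene (C1 carries the carboxyl, C2 the secondary methyl, C4a and C8a the angular methyls, C5 the 4-methylpent-3-enyl chain, C5=C6 the ring alkene). Retrosynthesis cuts first the glyceride C–O bond (acid + (R)-glycidyl acetate), then, after a C3=C4 alkene is put back, both ring-A bonds C1–C2 and C4a–C8a at once by an intramolecular Diels–Alder reaction.
- Enabling feature: in ring A these two bonds lie para to each other. They are joined on one side by the single bond C8a–C1, which carries the acyl group on C1 (a latent Z-enoyl dienophile C1=C8a), and on the other by C2–C3–C4–C4a (a latent E,E-diene). Ring B (C4a–C5=C6–C7–C8–C8a) is then exactly a four-atom tether from diene terminus C4a to dienophile carbon C8a.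
- The acyclic (2Z,6Z,8E,10E)-tetraenoyl imide is cut at its C3–C4 bond (sp3–sp2 Negishi coupling), at the diene (alkyne carboalumination/alkenyl coupling, Sonogashira coupling) and at the trisubstituted 6Z alkene (metallate rearrangement of lithiated dihydrofuran).
- Forward order: the chain is grown linearly from dihydrofuran and joined to the iodo-enoyl imide; rings A and B then arise together in one step. The helper groups are removed afterwards: the auxiliary by reduction, the C3=C4 alkene by hydrogenation, and the kinetic C1 configuration by epimerisation.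
- Stereochemistry: C2, C4a and C8a come from the alkene geometries, the endo transition state and the (R)-benzyloxazolidinone; C1 comes from thermodynamic epimerisation of the aldehyde; the glycerol centre comes from (S)-glycidol.

Key step: step 8

Assumption: the chelated s-cis model known for (E)-enoyl oxazolidinones is taken to hold for the (2Z)-3,3-disubstituted enoyl imide of the key step, and the (4R)-auxiliary is chosen on that basis.

**Step 1**
Reactants: 1 2,3-dihydrofuran; 2 5-bromo-2-methylpent-2-ene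
Product: 7 (3Z)-4-iodo-8-methylnona-3,7-dien-1-ol, via 4,5-dihydrofuran-2-yllithium 3 (not isolated), via (4-methylpent-3-en-1-yl)lithium 4 (not isolated), via lithium bis(4-methylpent-3-en-1-yl)cuprate 5 (not isolated), via ring-opened alkenylcuprate 6 (not isolated)
Conditions: 1, t-BuLi, THF–pentane, −78 to 0 °C; separately 2 (2 equiv), Li, Et2O, −10 °C, then CuBr·SMe2, Et2O–Me2S, −45 °C; combine at −45 °C, warm to rt; I2, THF, −78 to 0 °C; H2O
Reagents that add atoms: iodine II
Why: This is a 1,2-metallate rearrangement of an α-alkoxyalkenyl cuprate, in which the alkyl ligand migrates from copper to the lithiated carbon with inversion and expels the ring oxygen, so the new chain ends trans to the hydroxyethyl arm and copper (then iodine, with retention) cis to it, which fixes the 3Z geometry.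

**Step 2**
Reactants: 7 (3Z)-4-iodo-8-methylnona-3,7-dien-1-ol
Product: 9 (3Z)-4-ethynyl-8-methylnona-3,7-dien-1-ol, via silylated enyne 8 (not isolated)
Conditions: Me3SiC≡CH, PdCl2(PPh3)2 (3 mol %), CuI (6 mol %), Et3N, THF, rt; then K2CO3, MeOH, rt
Reagents that add atoms: ethynyltrimethylsilane C#C[Si](C)(C)C
Why: Sonogashira coupling at the alkenyl iodide should proceed with retention of the 3Z geometry, and methanolysis of the C–Si bond then frees the terminal alkyne.

**Step 3**
Reactants: 9 (3Z)-4-ethynyl-8-methylnona-3,7-dien-1-ol; 10 (E)-1-bromoprop-1-ene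
Product: 12 (3Z,5E,7E)-5-methyl-4-(4-methylpent-3-en-1-yl)nona-3,5,7-trien-1-ol, via alkenylalane 11 (not isolated)
Conditions: Me3Al (3.5 equiv), Cp2ZrCl2 (0.5 equiv), CH2Cl2, 0 °C to rt; then 10, Pd(PPh3)4 (5 mol %), ZnCl2, THF, rt; aqueous work-up
Reagents that add atoms: trimethylaluminium C[Al](C)C
Why: Zirconium-catalysed syn-carboalumination puts the methyl on the internal alkyne carbon and aluminium on the terminus cis to it, and the palladium/zinc-mediated Negishi coupling with the (E)-bromide retains both geometries, which gives the 5E,7E diene.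

**Step 4**
Reactants: 12 (3Z,5E,7E)-5-methyl-4-(4-methylpent-3-en-1-yl)nona-3,5,7-trien-1-ol
Product: 13 (2E,4E,6Z)-9-iodo-5-methyl-6-(4-methylpent-3-en-1-yl)nona-2,4,6-triene
Conditions: I2, PPh3, imidazole, CH2Cl2, 0 °C, dark
Reagents that add atoms: iodine II
Why: Appel-type activation of the primary alcohol and SN2 displacement by iodide should proceed under neutral conditions that leave the triene untouched.

**Step 5**
Reactants: 14 but-2-ynoic acid; 15 (4R)-4-benzyl-1,3-oxazolidin-2-one
Product: 17 (4R)-4-benzyl-3-(but-2-ynoyl)-1,3-oxazolidin-2-one, via mixed pivalic anhydride 16 (not isolated)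
Conditions: t-BuCOCl, Et3N, THF, −20 °C; then 15, LiCl, −20 °C to rt
Reagents that add atoms: none
Why: N-acylation through the mixed anhydride should occur at the less hindered alkynoyl carbonyl, the lithium-coordinated oxazolidinone acting as the nucleophile.

**Step 6**
Reactants: 17 (4R)-4-benzyl-3-(but-2-ynoyl)-1,3-oxazolidin-2-one
Product: 18 (4R)-4-benzyl-3-[(2Z)-3-iodobut-2-enoyl]-1,3-oxazolidin-2-one
Conditions: NaI, AcOH, 70 °C
Reagents that add atoms: sodium iodide [Na+].[I-]
Why: Conjugate addition of iodide to the ynoyl group and protonation of the allenoate anti to iodine (hydroiodination of an electron-poor alkyne) should give the kinetic Z isomer with iodine cis to the carbonyl.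

**Step 7**
Reactants: 13 (2E,4E,6Z)-9-iodo-5-methyl-6-(4-methylpent-3-en-1-yl)nona-2,4,6-triene; 18 (4R)-4-benzyl-3-[(2Z)-3-iodobut-2-enoyl]-1,3-oxazolidin-2-one
Product: 21 (4R)-4-benzyl-3-[(2Z,6Z,8E,10E)-3,8-dimethyl-7-(4-methylpent-3-en-1-yl)dodeca-2,6,8,10-tetraenoyl]-1,3-oxazolidin-2-one, via homoallylic organolithium 19 (not isolated), via alkylzinc chloride 20 (not isolated)
Conditions: 13, t-BuLi (2.1 equiv), Et2O, −78 °C, 10 min; ZnCl2 (THF), −78 °C to rt; then 18, Pd(PPh3)4 (5 mol %), THF, rt
Reagents that add atoms: none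
Why: Iodine–lithium exchange and transmetalation give a primary alkylzinc that should undergo Negishi sp3–sp2 coupling at the activated β-iodoenoyl C–I bond with retention, so the chain ends cis to the carbonyl (2Z).

**Step 8**
Reactants: 21 (4R)-4-benzyl-3-[(2Z,6Z,8E,10E)-3,8-dimethyl-7-(4-methylpent-3-en-1-yl)dodeca-2,6,8,10-tetraenoyl]-1,3-oxazolidin-2-one
Product: 22 (4R)-4-benzyl-3-{[(1R,2R,4aR,8aR)-2,4a,8a-trimethyl-5-(4-methylpent-3-en-1-yl)-1,2,4a,7,8,8a-hexahydronaphthalen-1-yl]carbonyl}-1,3-oxazolidin-2-one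
Conditions: Me2AlCl (1.5 equiv), CH2Cl2 (0.01 M), −30 to 0 °C
Reagents that add atoms: none
Why: Me2AlCl ionises the bidentate imide to a cationic chelate whose s-cis (Z)-enoyl group (chain C2=C3, later C1 and C8a) is a strongly activated dienophile, and the (8E,10E)-diene (chain C8–C11, later C4a, C4, C3, C2) adds to it suprafacially in an asynchronous [4+2] cycloaddition with the C8a–C4a bond leading; the closest known reaction type is the Lewis-acid-promoted type 1 intramolecular Diels–Alder reaction of trienoyl oxazolidinones of the 1,3,9-decatriene class. Ring A is closed as a cyclohexene by the cycloaddition itself (both new σ-bonds), and ring B is closed at the same moment by the C4a–C8a bond across the four-atom tether C5=C6–C7–C8, whose preset 6Z alkene makes the forming ring a cyclohexene half-chair. At C8a and C4a the Z-dienophile carries acyl group and tether on the same side, so the endo preference of the chelated acyl group places the tether under the diene and gives the cis ring fusion with both angular methyls syn, while the absolute sense comes from the (4R)-benzyl group, which blocks one face of the planar chelate. C2 follows from the 10E geometry (methyl outside, hence cis to the endo acyl group), and C1 is formed with the acyl group cis to the C2 methyl, that is epimeric to the target, which step 11 corrects. The step needs endo and π-facial selectivity and enough reactivity to join two fully substituted carbons below the temperature at which the Z-methyl diene undergoes 1,5-hydrogen shifts; the cationic chelate, the Z geometry of the dienophile and the conformationally restricted tether are meant to secure these.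

**Step 9**
Reactants: 22 (4R)-4-benzyl-3-{[(1R,2R,4aR,8aR)-2,4a,8a-trimethyl-5-(4-methylpent-3-en-1-yl)-1,2,4a,7,8,8a-hexahydronaphthalen-1-yl]carbonyl}-1,3-oxazolidin-2-one
Product: 23 [(1R,2R,4aR,8aR)-2,4a,8a-trimethyl-5-(4-methylpent-3-en-1-yl)-1,2,4a,7,8,8a-hexahydronaphthalen-1-yl]methanol
Conditions: LiBH4, MeOH (1 equiv), Et2O, 0 °C
Reagents that add atoms: none
Why: Reductive cleavage of the N-acyloxazolidinone should occur at the lithium-chelated exocyclic carbonyl, which releases the auxiliary and gives the primary alcohol without touching the stereocentres.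

**Step 10**
Reactants: 23 [(1R,2R,4aR,8aR)-2,4a,8a-trimethyl-5-(4-methylpent-3-en-1-yl)-1,2,4a,7,8,8a-hexahydronaphthalen-1-yl]methanol
Product: 24 [(1R,2R,4aR,8aR)-2,4a,8a-trimethyl-5-(4-methylpent-3-en-1-yl)-1,2,3,4,4a,7,8,8a-octahydronaphthalen-1-yl]methanol
Conditions: H2 (3 atm), RhCl(PPh3)3 (10 mol %), benzene, rt
Reagents that add atoms: none
Why: Homogeneous hydrogenation with RhCl(PPh3)3 discriminates strongly by alkene substitution, so the cis-disubstituted C3=C4 bond should be reduced while the two trisubstituted alkenes (C5=C6 is also shielded by C4a) remain.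

**Step 11**
Reactants: 24 [(1R,2R,4aR,8aR)-2,4a,8a-trimethyl-5-(4-methylpent-3-en-1-yl)-1,2,3,4,4a,7,8,8a-octahydronaphthalen-1-yl]methanol
Product: 26 (1S,2R,4aR,8aR)-2,4a,8a-trimethyl-5-(4-methylpent-3-en-1-yl)-1,2,3,4,4a,7,8,8a-octahydronaphthalene-1-carbaldehyde, via kinetic C1-epimeric aldehyde 25 (not isolated)
Conditions: Dess–Martin periodinane, CH2Cl2, 0 °C to rt; filter; then K2CO3, MeOH, rt
Reagents that add atoms: none
Why: Dess–Martin oxidation gives the aldehyde, and base-mediated enolisation should equilibrate C1 to the epimer with the formyl group equatorial and trans to the C2 methyl, because the kinetic epimer must either hold the formyl group 1,3-diaxial to C5 or hold the C2 methyl 1,3-diaxial to C8; this sets the C1 configuration of the target.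

**Step 12**
Reactants: 26 (1S,2R,4aR,8aR)-2,4a,8a-trimethyl-5-(4-methylpent-3-en-1-yl)-1,2,3,4,4a,7,8,8a-octahydronaphthalene-1-carbaldehyde
Product: 27 (1S,2R,4aR,8aR)-2,4a,8a-trimethyl-5-(4-methylpent-3-en-1-yl)-1,2,3,4,4a,7,8,8a-octahydronaphthalene-1-carboxylic acid
Conditions: NaClO2, NaH2PO4, 2-methylbut-2-ene (excess), t-BuOH–H2O, 0 °C to rt
Reagents that add atoms: sodium chlorite [Na+].[O-]Cl=O
Why: Pinnick oxidation should convert the hindered aldehyde to the acid under buffered conditions that do not epimerise C1, the alkene scavenger removing HOCl before it can attack the two trisubstituted alkenes.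

**Step 13**
Reactants: 28 (2S)-oxiran-2-ylmethanol
Product: 29 (2R)-oxiran-2-ylmethyl acetate
Conditions: Ac2O, Et3N, DMAP (cat.), CH2Cl2, 0 °C
Reagents that add atoms: acetic anhydride CC(=O)OC(C)=O
Why: Simple O-acetylation leaves the stereocentre untouched (only its descriptor changes from S to R).

**Step 14**
Reactants: 27 (1S,2R,4aR,8aR)-2,4a,8a-trimethyl-5-(4-methylpent-3-en-1-yl)-1,2,3,4,4a,7,8,8a-octahydronaphthalene-1-carboxylic acid; 29 (2R)-oxiran-2-ylmethyl acetate
Product: 30 (2S)-3-acetoxy-2-hydroxypropyl (1S,2R,4aR,8aR)-2,4a,8a-trimethyl-5-(4-methylpent-3-en-1-yl)-1,2,3,4,4a,7,8,8a-octahydronaphthalene-1-carboxylate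
Conditions: (R,R)-(salen)Co(OAc) (5 mol %; trivalent cobalt, salen = N,N'-bis(3,5-di-tert-butylsalicylidene)cyclohexane-1,2-diamine dianion), i-Pr2NEt (0.5 equiv), t-BuOMe, 0 °C to rt
Reagents that add atoms: none
Why: Cobalt–salen-catalysed SN2 opening of the terminal epoxide by the carboxylate should occur at the unsubstituted carbon, so the ester forms by O-alkylation (insensitive to the hindrance at C1), the secondary hydroxyl is set free directly and the glycerol stereocentre is retained.

**Compound list**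

1 | 2,3-dihydrofuran | C1=COCC1 | starting material
2 | 5-bromo-2-methylpent-2-ene | CC(C)=CCCBr | starting material
3 | 4,5-dihydrofuran-2-yllithium | [Li]C1=CCCO1 | intermediate
4 | (4-methylpent-3-en-1-yl)lithium | [Li]CCC=C(C)C | intermediate
5 | lithium bis(4-methylpent-3-en-1-yl)cuprate | CC(C)=CCC[Cu-]CCC=C(C)C.[Li+] | intermediate
6 | ring-opened alkenylcuprate (lithium alkoxide, copper cis to the oxyethyl arm) | [Li]OCC/C=C(\[Cu-]CCC=C(C)C)CCC=C(C)C.[Li+] | intermediate
7 | (3Z)-4-iodo-8-methylnona-3,7-dien-1-ol | OCC/C=C(\I)CCC=C(C)C | intermediate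
8 | (3Z)-8-methyl-4-[(trimethylsilyl)ethynyl]nona-3,7-dien-1-ol | OCC/C=C(\C#C[Si](C)(C)C)CCC=C(C)C | intermediate
9 | (3Z)-4-ethynyl-8-methylnona-3,7-dien-1-ol | OCC/C=C(\C#C)CCC=C(C)C | intermediate
10 | (E)-1-bromoprop-1-ene | C/C=C/Br | starting material
11 | dimethylaluminium (3Z,5E)-6-(dimethylalumanyl)-5-methyl-4-(4-methylpent-3-en-1-yl)hexa-3,5-dien-1-olate | C[Al](C)OCC/C=C(CCC=C(C)C)\C(C)=C\[Al](C)C | intermediate
12 | (3Z,5E,7E)-5-methyl-4-(4-methylpent-3-en-1-yl)nona-3,5,7-trien-1-ol | OCC/C=C(CCC=C(C)C)\C(C)=C\C=C\C | intermediate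
13 | (2E,4E,6Z)-9-iodo-5-methyl-6-(4-methylpent-3-en-1-yl)nona-2,4,6-triene | ICC/C=C(CCC=C(C)C)\C(C)=C\C=C\C | intermediate
14 | but-2-ynoic acid | CC#CC(=O)O | starting material
15 | (4R)-4-benzyl-1,3-oxazolidin-2-one | O=C1N[C@H](Cc2ccccc2)CO1 | starting material
16 | but-2-ynoic pivalic anhydride | CC#CC(=O)OC(=O)C(C)(C)C | intermediate
17 | (4R)-4-benzyl-3-(but-2-ynoyl)-1,3-oxazolidin-2-one | CC#CC(=O)N1[C@H](Cc2ccccc2)COC1=O | intermediate
18 | (4R)-4-benzyl-3-[(2Z)-3-iodobut-2-enoyl]-1,3-oxazolidin-2-one | C/C(I)=C/C(=O)N1[C@H](Cc2ccccc2)COC1=O | intermediate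
19 | [(3Z,5E,7E)-5-methyl-4-(4-methylpent-3-en-1-yl)nona-3,5,7-trien-1-yl]lithium | [Li]CC/C=C(CCC=C(C)C)\C(C)=C\C=C\C | intermediate
20 | chloro[(3Z,5E,7E)-5-methyl-4-(4-methylpent-3-en-1-yl)nona-3,5,7-trien-1-yl]zinc | Cl[Zn]CC/C=C(CCC=C(C)C)\C(C)=C\C=C\C | intermediate
21 | (4R)-4-benzyl-3-[(2Z,6Z,8E,10E)-3,8-dimethyl-7-(4-methylpent-3-en-1-yl)dodeca-2,6,8,10-tetraenoyl]-1,3-oxazolidin-2-one | C/C(CC/C=C(CCC=C(C)C)\C(C)=C\C=C\C)=C/C(=O)N1[C@H](Cc2ccccc2)COC1=O | intermediate
22 | (4R)-4-benzyl-3-{[(1R,2R,4aR,8aR)-2,4a,8a-trimethyl-5-(4-methylpent-3-en-1-yl)-1,2,4a,7,8,8a-hexahydronaphthalen-1-yl]carbonyl}-1,3-oxazolidin-2-one | O=C([C@@H]1[C@H](C)C=C[C@]2(C)C(CCC=C(C)C)=CCC[C@]12C)N1[C@H](Cc2ccccc2)COC1=O | intermediate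
23 | [(1R,2R,4aR,8aR)-2,4a,8a-trimethyl-5-(4-methylpent-3-en-1-yl)-1,2,4a,7,8,8a-hexahydronaphthalen-1-yl]methanol | OC[C@@H]1[C@H](C)C=C[C@]2(C)C(CCC=C(C)C)=CCC[C@]12C | intermediate
24 | [(1R,2R,4aR,8aR)-2,4a,8a-trimethyl-5-(4-methylpent-3-en-1-yl)-1,2,3,4,4a,7,8,8a-octahydronaphthalen-1-yl]methanol | OC[C@@H]1[C@H](C)CC[C@]2(C)C(CCC=C(C)C)=CCC[C@]12C | intermediate
25 | (1R,2R,4aR,8aR)-2,4a,8a-trimethyl-5-(4-methylpent-3-en-1-yl)-1,2,3,4,4a,7,8,8a-octahydronaphthalene-1-carbaldehyde | O=C[C@@H]1[C@H](C)CC[C@]2(C)C(CCC=C(C)C)=CCC[C@]12C | intermediate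
26 | (1S,2R,4aR,8aR)-2,4a,8a-trimethyl-5-(4-methylpent-3-en-1-yl)-1,2,3,4,4a,7,8,8a-octahydronaphthalene-1-carbaldehyde | O=C[C@H]1[C@H](C)CC[C@]2(C)C(CCC=C(C)C)=CCC[C@]12C | intermediate
27 | (1S,2R,4aR,8aR)-2,4a,8a-trimethyl-5-(4-methylpent-3-en-1-yl)-1,2,3,4,4a,7,8,8a-octahydronaphthalene-1-carboxylic acid | OC(=O)[C@H]1[C@H](C)CC[C@]2(C)C(CCC=C(C)C)=CCC[C@]12C | intermediate
28 | (2S)-oxiran-2-ylmethanol | OC[C@H]1CO1 | starting material
29 | (2R)-oxiran-2-ylmethyl acetate | CC(=O)OC[C@H]1CO1 | intermediate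
30 | (2S)-3-acetoxy-2-hydroxypropyl (1S,2R,4aR,8aR)-2,4a,8a-trimethyl-5-(4-methylpent-3-en-1-yl)-1,2,3,4,4a,7,8,8a-octahydronaphthalene-1-carboxylate | CC(=O)OC[C@H](O)COC(=O)[C@H]1[C@H](C)CC[C@]2(C)C(CCC=C(C)C)=CCC[C@]12C | target

**Step count and risks**

Total step count: 14. Longest linear sequence: 11 steps (steps 1, 2, 3, 4, 7, 8, 9, 10, 11, 12, 14).

The three steps most likely to fail are steps 8, 7 and 10.

Step 8. The cycloaddition must join two fully substituted carbons with a diene that carries an inside methyl group, so it may be too slow at the temperatures at which the Lewis acid leaves the triene alone. Cationic oligomerisation may then take over, and endo or facial control may erode if the hindered Z-enoyl group twists out of the chelate plane. The fallback replaces auxiliary control by catalyst control on a smaller, more electrophilic dienophile. It sets out from 21 and returns at 23. Reduction of 21 with i-Bu2AlH (CH2Cl2, −78 °C) would split off the auxiliary and give (2Z,6Z,8E,10E)-3,8-dimethyl-7-(4-methylpent-3-en-1-yl)dodeca-2,6,8,10-tetraen-1-ol F1. Oxidation with MnO2 would give (2Z,6Z,8E,10E)-3,8-dimethyl-7-(4-methylpent-3-en-1-yl)dodeca-2,6,8,10-tetraenal F2. Cyclisation of F2 under a chiral cationic oxazaborolidinium triflimide (proline-derived, B-o-tolyl, CH2Cl2, −78 to −40 °C; antipode chosen from the formyl C–H···O binding model so that the diene adds to the same face as in step 8) would give (1R,2R,4aR,8aR)-2,4a,8a-trimethyl-5-(4-methylpent-3-en-1-yl)-1,2,4a,7,8,8a-hexahydronaphthalene-1-carbaldehyde F3. NaBH4 (MeOH, 0 °C) would then reduce F3 to 23.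

Step 7. The homoallylic organolithium may close reversibly onto the neighbouring alkene, because the resulting cyclopropylcarbinyl anion is dienyl-stabilised; this would scramble the 6Z geometry, and the organolithium may also add to the triene before it is transmetalated. The fallback uses the iodide as an electrophile and builds the Z-enoate by stereospecific carbocupration. It sets out from 13 and returns at 21. Alkylation of dilithium propiolate with 13 (THF–DMPU) would give (6Z,8E,10E)-8-methyl-7-(4-methylpent-3-en-1-yl)dodeca-6,8,10-trien-2-ynoic acid F4. Esterification (MeI, K2CO3, DMF) would give its methyl ester F5. Syn addition of Me2CuLi (THF, −78 °C, protonation at −78 °C) would give methyl (2Z,6Z,8E,10E)-3,8-dimethyl-7-(4-methylpent-3-en-1-yl)dodeca-2,6,8,10-tetraenoate F6. Saponification (LiOH, THF–H2O) would give the (2Z)-acid F7, and acylation of lithiated 15 through the pivalic mixed anhydride would give 21.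

Step 10. Hydrogen may be delivered to the exposed side-chain alkene at a rate comparable to that at the ring alkene, which is hindered by C4a, leading to over-reduction. The fallback masks the side-chain alkene. It sets out from 23 and returns at 24. One equivalent of mCPBA (CH2Cl2, NaHCO3, −20 °C) should epoxidise the most accessible trisubstituted alkene to [(1R,2R,4aR,8aR)-5-[2-(3,3-dimethyloxiran-2-yl)ethyl]-2,4a,8a-trimethyl-1,2,4a,7,8,8a-hexahydronaphthalen-1-yl]methanol F8 (epimers at the oxirane carbon). Hydrogenation over RhCl(PPh3)3 at higher pressure would then give the octahydro epoxide F9, and deoxygenation with WCl6/n-BuLi (THF, rt) would restore the alkene and give 24.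

**Further compounds**

F1 | step 8 | (2Z,6Z,8E,10E)-3,8-dimethyl-7-(4-methylpent-3-en-1-yl)dodeca-2,6,8,10-tetraen-1-ol | OC/C=C(C)\CC/C=C(CCC=C(C)C)\C(C)=C\C=C\C
F2 | step 8 | (2Z,6Z,8E,10E)-3,8-dimethyl-7-(4-methylpent-3-en-1-yl)dodeca-2,6,8,10-tetraenal | O=C/C=C(C)\CC/C=C(CCC=C(C)C)\C(C)=C\C=C\C
F3 | step 8 | (1R,2R,4aR,8aR)-2,4a,8a-trimethyl-5-(4-methylpent-3-en-1-yl)-1,2,4a,7,8,8a-hexahydronaphthalene-1-carbaldehyde | O=C[C@@H]1[C@H](C)C=C[C@]2(C)C(CCC=C(C)C)=CCC[C@]12C
F4 | step 7 | (6Z,8E,10E)-8-methyl-7-(4-methylpent-3-en-1-yl)dodeca-6,8,10-trien-2-ynoic acid | OC(=O)C#CCC/C=C(CCC=C(C)C)\C(C)=C\C=C\C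
F5 | step 7 | methyl (6Z,8E,10E)-8-methyl-7-(4-methylpent-3-en-1-yl)dodeca-6,8,10-trien-2-ynoate | COC(=O)C#CCC/C=C(CCC=C(C)C)\C(C)=C\C=C\C
F6 | step 7 | methyl (2Z,6Z,8E,10E)-3,8-dimethyl-7-(4-methylpent-3-en-1-yl)dodeca-2,6,8,10-tetraenoate | COC(=O)/C=C(C)\CC/C=C(CCC=C(C)C)\C(C)=C\C=C\C
F7 | step 7 | (2Z,6Z,8E,10E)-3,8-dimethyl-7-(4-methylpent-3-en-1-yl)dodeca-2,6,8,10-tetraenoic acid | OC(=O)/C=C(C)\CC/C=C(CCC=C(C)C)\C(C)=C\C=C\C
F8 | step 10 | [(1R,2R,4aR,8aR)-5-[2-(3,3-dimethyloxiran-2-yl)ethyl]-2,4a,8a-trimethyl-1,2,4a,7,8,8a-hexahydronaphthalen-1-yl]methanol | OC[C@@H]1[C@H](C)C=C[C@]2(C)C(CCC3OC3(C)C)=CCC[C@]12C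
F9 | step 10 | [(1R,2R,4aR,8aR)-5-[2-(3,3-dimethyloxiran-2-yl)ethyl]-2,4a,8a-trimethyl-1,2,3,4,4a,7,8,8a-octahydronaphthalen-1-yl]methanol | OC[C@@H]1[C@H](C)CC[C@]2(C)C(CCC3OC3(C)C)=CCC[C@]12C
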